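## Retrosynthetic overview

- Target locants: C1 = C(OH)CH2OBz, C7 = that CH2, C2 = C=O, C3=C4, C5 = CHOBz, C6 = CHOH. Zeylenone 17 ⇐ acetonide 16 ⇐ enone 13 ⇐ allylboronate ester 10. Only functional-group changes lie between them: C7 CO2R → CH2OBz, C2 B → OH → C=O, and PMB → Bz at C5.
- Enabling feature: the array C7–C1–C2–C3=C4 of the cyclohexenone ring. With C7 raised to the acid level it is a γ,δ-unsaturated acid, which is a Claisen retron. Cutting C1–C2 and re-joining the carboxyl oxygen to C4 gives the six-membered lactone ring O–C7–C1–C6–C5–C4, with a C3=C2 alkenylboronate arm on C4.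
- That ring is a D-mannono-1,5-lactone. C7, C1, C6, C5, C4 and C3 are mannose C1–C6, and C2 comes from Cl2CHBpin. C6 and C5 come from the chiral pool, the cis C1/C6 diol is the mannose 2,3-acetonide, and the C4–O stereocentre is sacrificed to write C1.
- Ring order: the pyranose ring (chiral pool) and the dioxolane are temporary and come first. The carbocycle is the only skeletal ring that is built. It is closed last, in step 7, while the pyranone ring is unzipped. The phenyl rings arrive with BzCl.

Key step: step 7

Assumption: 1, 7, 15 and the reagents named in the conditions are taken as commercial. The configuration drawn at the boron- or hydroxyl-bearing carbon of 10–12 is the one predicted from the boat transition state. It does not matter for the target, because this centre becomes the ketone.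

## Route

Step 1
Reactants: 1 phenyl 1-thio-α-D-mannopyranoside
Product: 2 phenyl 4,6-O-[(R)-4-methoxybenzylidene]-1-thio-α-D-mannopyranoside
Conditions: 4-MeOC6H4CH(OMe)2 (1.1 equiv), CSA (cat.), DMF, 50 °C, reduced pressure
Reagents that add atoms: 4-methoxybenzaldehyde dimethyl acetal, COC(OC)c1ccc(OC)cc1
Why: Acid-catalysed transacetalisation under thermodynamic control should select the 4,6-diol, because only it gives a trans-fused 1,3-dioxane chair, and should set the new acetal centre with the aryl group equatorial.

Step 2
Reactants: 2 phenyl 4,6-O-(4-methoxybenzylidene)-1-thio-α-D-mannopyranoside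
Product: 3 phenyl 2,3-O-isopropylidene-4,6-O-(4-methoxybenzylidene)-1-thio-α-D-mannopyranoside
Conditions: 2-methoxypropene, PPTS (cat.), CH2Cl2, 0 °C to rt
Reagents that add atoms: 2-methoxypropene, COC(C)=C
Why: Mild acid-catalysed ketalisation of the remaining cis-2,3-diol should give the cis-fused dioxolane without exchange of the aryl acetal and creates no new stereocentre.

Step 3
Reactants: 3 phenyl 2,3-O-isopropylidene-4,6-O-(4-methoxybenzylidene)-1-thio-α-D-mannopyranoside
Product: 4 phenyl 2,3-O-isopropylidene-4-O-(4-methoxybenzyl)-1-thio-α-D-mannopyranoside (free 6-OH)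
Conditions: DIBAL-H (toluene solution), toluene, −40 to 0 °C; Rochelle salt
Reagents that add atoms: none
Why: In this regioselective reductive acetal opening the aluminium binds the less hindered O6, the C–O6 bond ionises with help from the anisyl group and hydride is delivered, so the PMB ether should stay on O4 and the primary alcohol is freed.

Step 4
Reactants: 4 phenyl 2,3-O-isopropylidene-4-O-(4-methoxybenzyl)-1-thio-α-D-mannopyranoside
Product: 5 2,3-O-isopropylidene-4-O-(4-methoxybenzyl)-D-mannopyranose (lactol, α/β)
Conditions: NBS, acetone–H2O (9:1), −20 to 0 °C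
Reagents that add atoms: water, O
Why: Halonium-promoted thioglycoside hydrolysis works because sulfur is the most nucleophilic site, and the large excess of water should intercept the oxocarbenium ion to give an anomeric mixture that is erased in step 5.

Step 5
Reactants: 5 2,3-O-isopropylidene-4-O-(4-methoxybenzyl)-D-mannopyranose
Product: 6 2,3-O-isopropylidene-4-O-(4-methoxybenzyl)-D-manno-hexodialdono-1,5-lactone (C1 lactone, C6 aldehyde)
Conditions: Dess–Martin periodinane (3 equiv), CH2Cl2, 0 °C to rt; used crude
Reagents that add atoms: none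
Why: A double Dess–Martin oxidation should take the lactol to the δ-lactone and the primary alcohol to the aldehyde under base-free conditions, so the α-stereocentre of the aldehyde is not epimerised, and the blocked O4 prevents isomerisation to the γ-lactone.

Step 6
Reactants: 6 aldehyde lactone; 7 2-(dichloromethyl)-4,4,5,5-tetramethyl-1,3,2-dioxaborolane
Product: 8 (E)-6,7-dideoxy-2,3-O-isopropylidene-4-O-(4-methoxybenzyl)-7-(pinacolatoboryl)-D-manno-hept-6-enono-1,5-lactone
Conditions: 7 (2 equiv), CrCl2 (8 equiv), LiI (4 equiv), THF, rt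
Reagents that add atoms: 7 2-(dichloromethyl)-4,4,5,5-tetramethyl-1,3,2-dioxaborolane, ClC(Cl)B1OC(C)(C)C(C)(C)O1
Why: In the Takai–Utimoto olefination (boron variant) an α-boryl gem-dichromium species adds to the aldehyde and eliminates to the E-alkenylboronate under non-basic conditions, so the lactone, the α-stereocentre and the β-OPMB group should stay intact.

Step 7
Reactants: 8 (E)-alkenylboronate δ-lactone
Product: 10 tert-butyldimethylsilyl 1,6-O-isopropylidene-1,6-dihydroxy-5-(4-methoxybenzyloxy)-2-(pinacolatoboryl)cyclohex-3-ene-1-carboxylate (C1–O cis to C6–O; C5–O trans to C6–O; C2–B trans to C1–O), via silyl ketene acetal 9 (not isolated)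
Conditions: LiHMDS, TBSCl, THF–DMPU, −78 to 0 °C; then toluene, 100 °C
Reagents that add atoms: tert-butyldimethylsilyl chloride, CC(C)(C)[Si](C)(C)Cl
Why: LiHMDS removes the lactone α-H (mannose H-2) and TBSCl traps the enolate on oxygen as the cyclic silyl ketene acetal 9, whose allyl vinyl ether unit C1=C7(OTBS)–O–C4–C3=C2 undergoes on heating a concerted suprafacial [3,3]-sigmatropic shift that makes C1–C2, breaks C4–O and delivers C3=C4 and the C7 silyl ester in the same event. The reaction type is the Ireland–Claisen rearrangement, with close precedent in the conversion of 6-alkenyl δ-lactone silyl ketene acetals into cyclohex-3-enecarboxylates, in the thermal Claisen carbocyclisation of 5-vinyl glycals, and in Ireland–Claisen reactions of 3-boryl allyl esters that give α-substituted allylboronates. The cyclohexene is closed by this [3,3] shift through a boat transition state, because the two-carbon C6–C5 bridge between the reacting termini excludes the chair. C1 is controlled by the sacrificial C4–O stereocentre (mannose C5), since the alkenyl arm stands on the β-face and can reach only that face of the planar ketene acetal carbon, which places C1–O cis to C6–O, while C2 follows from the E-alkene in the boat (boron trans to C1–O) and is erased in step 10. The step needs enolisation without β-elimination of the C6 oxygen, and the cis-fused dioxolane secures this by holding that C–O bond near the enolate plane (O–C–C–O about 30°), a dihedral that also fits the boat geometry. Because C1 is planar in 9 either C1 epimer of the lactone would give the same product, and no regiochemical alternative exists because only one allyl ester unit is present.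

Step 8
Reactants: 10 silyl ester allylboronate
Product: 11 2-hydroxy-1,6-O-isopropylidene-1,6-dihydroxy-5-(4-methoxybenzyloxy)cyclohex-3-ene-1-carboxylic acid (C2–OH trans to C1–O)
Conditions: 30% H2O2, aq NaOH, THF, 0 °C to rt; then 1 M HCl to pH 4
Reagents that add atoms: hydrogen peroxide, OO
Why: Oxidation of the boronic ester by 1,2-migration from boron to oxygen should occur with retention and without allylic transposition, which places the oxygen regiospecifically on C2, and the labile silyl ester is hydrolysed in the same basic medium.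

Step 9
Reactants: 11 β-hydroxy acid
Product: 12 1-(hydroxymethyl)-1,6-O-isopropylidene-5-(4-methoxybenzyloxy)cyclohex-3-ene-1,2,6-triol (free C7–OH and C2–OH)
Conditions: LiAlH4, THF, 0 °C to reflux; Fieser work-up
Reagents that add atoms: none
Why: Hydride reduction of the carboxylate should give the neopentyl primary alcohol C7, while the ketal, the PMB ether and the isolated alkene are inert and no stereocentre is touched.

Step 10
Reactants: 12 diol
Product: 13 6-(hydroxymethyl)-5,6-O-isopropylidene-5,6-dihydroxy-4-(4-methoxybenzyloxy)cyclohex-2-enone (target locants: C2 ketone, C7–OH free)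
Conditions: activated MnO2 (excess), CH2Cl2, rt
Reagents that add atoms: none
Why: Chemoselective MnO2 oxidation should convert only the allylic C2 carbinol, whose C–H is predicted pseudo-axial, into the enone, leave the saturated primary alcohol untouched and remove the C2 stereocentre.

Step 11
Reactants: 13 PMB-protected hydroxy enone
Product: 14 4-hydroxy-6-(hydroxymethyl)-5,6-O-isopropylidene-5,6-dihydroxycyclohex-2-enone (free C5–OH and C7–OH)
Conditions: DDQ, CH2Cl2–pH 7 buffer (10:1), 0 °C to rt
Reagents that add atoms: none
Why: Oxidative PMB cleavage proceeds by hydride abstraction from the electron-rich benzylic position and hydrolysis of the oxocarbenium ion, so the C5 alcohol should be freed with retention while the ketal and the enone are untouched.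

Step 12
Reactants: 14 diol enone; 15 benzoyl chloride
Product: 16 zeylenone 1,6-acetonide (C5 and C7 dibenzoate)
Conditions: 15 (2.5 equiv), pyridine, DMAP (cat.), CH2Cl2, 0 °C to rt
Reagents that add atoms: 15 benzoyl chloride, O=C(Cl)c1ccccc1
Why: Nucleophile-catalysed acylation should esterify the only two free hydroxyl groups, and differentiation from C1–OH and C6–OH is guaranteed because these are locked in the ketal.

Step 13
Reactants: 16 zeylenone 1,6-acetonide
Product: 17 zeylenone, (1S,5R,6S)
Conditions: TFA–H2O (9:1), 0 °C to rt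
Reagents that add atoms: none
Why: Acid hydrolysis of the isopropylidene ketal should free the cis C1/C6 diol without epimerisation or elimination, because C1 carries no hydrogen, the benzoates tolerate aqueous acid and no C–O bond at a stereocentre is broken.

## Compound list

1 | phenyl 1-thio-α-D-mannopyranoside | OC[C@H]1O[C@H](Sc2ccccc2)[C@@H](O)[C@@H](O)[C@@H]1O | starting material
2 | phenyl 4,6-O-[(R)-4-methoxybenzylidene]-1-thio-α-D-mannopyranoside | COc1ccc(cc1)[C@@H]1OC[C@H]2O[C@H](Sc3ccccc3)[C@@H](O)[C@@H](O)[C@@H]2O1 | intermediate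
3 | phenyl 2,3-O-isopropylidene-4,6-O-[(R)-4-methoxybenzylidene]-1-thio-α-D-mannopyranoside | COc1ccc(cc1)[C@@H]1OC[C@H]2O[C@H](Sc3ccccc3)[C@H]3OC(C)(C)O[C@H]3[C@@H]2O1 | intermediate
4 | phenyl 2,3-O-isopropylidene-4-O-(4-methoxybenzyl)-1-thio-α-D-mannopyranoside | OC[C@H]1O[C@H](Sc2ccccc2)[C@H]2OC(C)(C)O[C@H]2[C@@H]1OCc1ccc(OC)cc1 | intermediate
5 | 2,3-O-isopropylidene-4-O-(4-methoxybenzyl)-D-mannopyranose (α/β) | OC[C@H]1OC(O)[C@H]2OC(C)(C)O[C@H]2[C@@H]1OCc1ccc(OC)cc1 | intermediate
6 | 2,3-O-isopropylidene-4-O-(4-methoxybenzyl)-D-manno-hexodialdono-1,5-lactone | O=C[C@H]1OC(=O)[C@H]2OC(C)(C)O[C@H]2[C@@H]1OCc1ccc(OC)cc1 | intermediate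
7 | 2-(dichloromethyl)-4,4,5,5-tetramethyl-1,3,2-dioxaborolane | ClC(Cl)B1OC(C)(C)C(C)(C)O1 | starting material
8 | (E)-alkenylboronate δ-lactone | CC1(C)OB(/C=C/[C@H]2OC(=O)[C@H]3OC(C)(C)O[C@H]3[C@@H]2OCc2ccc(OC)cc2)OC1(C)C | intermediate
9 | cyclic tert-butyldimethylsilyl ketene acetal of 8 | CC(C)(C)[Si](C)(C)OC1=C2OC(C)(C)O[C@H]2[C@H](OCc2ccc(OC)cc2)[C@@H](/C=C/B2OC(C)(C)C(C)(C)O2)O1 | intermediate
10 | TBS cyclohex-3-enecarboxylate with C2 allylboronate | CC(C)(C)[Si](C)(C)OC(=O)[C@]12OC(C)(C)O[C@H]1[C@H](OCc1ccc(OC)cc1)C=C[C@@H]2B1OC(C)(C)C(C)(C)O1 | intermediate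
11 | C2-hydroxy cyclohex-3-enecarboxylic acid | OC(=O)[C@]12OC(C)(C)O[C@H]1[C@H](OCc1ccc(OC)cc1)C=C[C@@H]2O | intermediate
12 | C7/C2 diol | OC[C@]12OC(C)(C)O[C@H]1[C@H](OCc1ccc(OC)cc1)C=C[C@@H]2O | intermediate
13 | C7-hydroxy enone, C5–OPMB | OC[C@]12OC(C)(C)O[C@H]1[C@H](OCc1ccc(OC)cc1)C=CC2=O | intermediate
14 | C5,C7-dihydroxy enone | OC[C@]12OC(C)(C)O[C@H]1[C@H](O)C=CC2=O | intermediate
15 | benzoyl chloride | O=C(Cl)c1ccccc1 | starting material
16 | zeylenone 1,6-acetonide | O=C(OC[C@]12OC(C)(C)O[C@H]1[C@H](OC(=O)c1ccccc1)C=CC2=O)c1ccccc1 | intermediate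
17 | zeylenone | O=C(OC[C@@]1(O)C(=O)C=C[C@@H](OC(=O)c2ccccc2)[C@@H]1O)c1ccccc1 | target

## Step count and main risks

Total step count: 13. Longest linear sequence: 13 (1 → 17).

**Step 7.** Enolisation could end in β-elimination of the C6 oxygen or in C-silylation. The electron-rich ketene acetal could also decompose before the strained boat transition state is reached.
- The fallback moves the ring closure from C1–C2 to C3=C4 and uses ring-closing metathesis. It sets out from 5 and comes back at 13.
- In this mapping mannose C1 becomes C2, a new CH2OH becomes C7 and mannose C5 becomes C4. This gives the same enantiomer.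
- Crossed aldol of 5 with aqueous formaldehyde (K2CO3, MeOH, heat) should give the 2-C-hydroxymethyl lactol F1, with the dioxolane kept cis-fused.
- Excess vinylmagnesium bromide opens it to the vinyl carbinol F2 as both carbinol epimers.
- NaIO4 cleaves the only free vicinal diol to the aldehyde F3, and methylenetriphenylphosphorane gives the diene F4.
- A second-generation Grubbs catalyst closes the cyclohexenediol F5. MnO2 then takes both carbinol epimers to 13.

**Step 6.** Cr(II) could reductively cleave the α-acyloxy C–O bond, or the aldehyde lactone could hydrate or epimerise before olefination.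
- The fallback builds the C3–C2 arm at the glycoside stage without chromium and installs boron last. It sets out from 4 and comes back at 8.
- Parikh–Doering oxidation of 4 gives the thioglycoside aldehyde F6.
- The Ohira–Bestmann reagent (K2CO3, MeOH) gives the alkyne F7.
- NBS in aqueous acetone gives the alkynyl lactol F8, and Dess–Martin oxidation gives the alkynyl lactone F9.
- Zirconocene-catalysed syn-hydroboration with pinacolborane then gives 8.

**Step 10.** The hindered allylic carbinol next to the quaternary centre could oxidise sluggishly, or the free β-hydroxy ketone could lose formaldehyde by retro-aldol.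
- The fallback caps C7 first and uses a non-selective oxidant. It sets out from 12 and comes back at 16.
- Selective benzoylation of the primary alcohol (BzCl, collidine, −40 °C) gives the monobenzoate F10.
- Dess–Martin oxidation gives the enone F11, and DDQ frees the C5 alcohol F12.
- Benzoylation of F12 gives 16.

## Further compounds

F1 | step 7 | 2-C-(hydroxymethyl)-2,3-O-isopropylidene-4-O-(4-methoxybenzyl)-D-mannopyranose | OC[C@H]1OC(O)[C@@]2(CO)OC(C)(C)O[C@H]2[C@@H]1OCc1ccc(OC)cc1
F2 | step 7 | open-chain vinyl carbinol (carbinol epimers) | C=CC(O)[C@@]1(CO)OC(C)(C)O[C@H]1[C@H](OCc1ccc(OC)cc1)[C@H](O)CO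
F3 | step 7 | α-(4-methoxybenzyloxy) aldehyde after glycol cleavage | C=CC(O)[C@@]1(CO)OC(C)(C)O[C@H]1[C@H](OCc1ccc(OC)cc1)C=O
F4 | step 7 | metathesis diene | C=CC(O)[C@@]1(CO)OC(C)(C)O[C@H]1[C@H](OCc1ccc(OC)cc1)C=C
F5 | step 7 | cyclohexenediol, C2 epimers of 12 | OC[C@]12OC(C)(C)O[C@H]1[C@H](OCc1ccc(OC)cc1)C=CC2O
F6 | step 6 | thioglycoside 6-aldehyde | O=C[C@H]1O[C@H](Sc2ccccc2)[C@H]2OC(C)(C)O[C@H]2[C@@H]1OCc1ccc(OC)cc1
F7 | step 6 | thioglycoside alkyne | C#C[C@H]1O[C@H](Sc2ccccc2)[C@H]2OC(C)(C)O[C@H]2[C@@H]1OCc1ccc(OC)cc1
F8 | step 6 | alkynyl lactol | C#C[C@H]1OC(O)[C@H]2OC(C)(C)O[C@H]2[C@@H]1OCc1ccc(OC)cc1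
F9 | step 6 | alkynyl δ-lactone | C#C[C@H]1OC(=O)[C@H]2OC(C)(C)O[C@H]2[C@@H]1OCc1ccc(OC)cc1
F10 | step 10 | C7 monobenzoate of 12 | O=C(OC[C@]12OC(C)(C)O[C@H]1[C@H](OCc1ccc(OC)cc1)C=C[C@@H]2O)c1ccccc1
F11 | step 10 | C7 benzoate enone, C5–OPMB | O=C(OC[C@]12OC(C)(C)O[C@H]1[C@H](OCc1ccc(OC)cc1)C=CC2=O)c1ccccc1
F12 | step 10 | C7 benzoate enone, C5–OH | O=C(OC[C@]12OC(C)(C)O[C@H]1[C@H](O)C=CC2=O)c1ccccc1
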